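**Plan**

1. Retrosynthesis: the three acetates and the C3 carbinol go back to a ketol with C3=O beside the tertiary methyl carbinol C4. This 2-hydroxy-2-methylcyclopentanone unit of the five-membered ring (C1–C5) is cut at C4–C5 by a retro-acyloin shift to a 1-acetylcyclobutanol (four-membered ring C1, C2, C3, C5) trans-fused to the seven-membered ring.
2. Enabling feature: carbonyl-level oxygen on C3 vicinal to the C4 methyl carbinol is exactly the product pattern of an α-ketol shift; release of four-ring strain drives C5 from C3 onto the acetyl carbon, which becomes C4.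
3. The cyclobutane is cut by retro-[2+2] into a cycloheptenone (C10=O, C1=C5) and 1,1-dimethoxyethene; C14 comes from methylenation of C10=O, the acetyl group from ethynyl addition and hydration.
4. The cycloheptenone goes back to tropone: isopropyl Grignard 1,8-addition (C7), reduction and inversion (C8), singlet-oxygen [4+2] and Kornblum–DeLaMare rearrangement (C6–OH, C10=O, C1=C5).
5. Forward ring order: seven-membered ring by dearomatising tropone, then the four-membered ring, then the five-membered ring by one-atom ring expansion.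
6. Stereochemistry: absolute configuration from lipase resolution at C8; C7/C8 trans by Mitsunobu inversion; C6 by O2 anti to isopropyl; C5 and C1 (trans fusion) in the photocycloaddition; C4 stereospecifically in the chelated ketol shift; C3 by hydroxyl-directed hydride.

Key step: step 12

Remark: positions are given in guaiane numbering (ring carbons C1–C10, C14 the exocyclic methylene carbon, C15 the methyl on C4) and α is the face of H-5 (target: 1β-H, 5α-H, trans-fused). The lipase is assumed to follow the usual preference for hydrolysing the ester of the (R)-carbinol faster.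

Step 1
Reactants: 1 tropone; 2 isopropylmagnesium bromide
Product: 4 rac-2-isopropylcyclohepta-3,5-dien-1-one, via bromomagnesium trienolate 3 (not isolated)
Conditions: 2 (1.1 equiv), THF, −78 °C; then sat. aq. NH4Cl at −78 °C
Reagents that add atoms: isopropylmagnesium bromide (2), CC(C)[Mg]Br
Why: Grignard reagents add to tropone in the 1,8-conjugate sense at C2 and kinetic C-protonation of the trienolate at the α-carbon should give the unconjugated 3,5-dienone; the new stereocentre (future C7) is racemic here and is resolved in step 4.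

Step 2
Reactants: 4 rac-2-isopropylcyclohepta-3,5-dien-1-one
Product: 5 rac-cis-2-isopropylcyclohepta-3,5-dien-1-ol
Conditions: iBu2AlH, CH2Cl2, −78 °C; aq. potassium sodium tartrate work-up
Reagents that add atoms: none
Why: hydride reduction of the ketone in which iBu2AlH should attack anti to the adjacent isopropyl group, so the new carbinol centre (future C8) comes out cis to isopropyl.

Step 3
Reactants: 5 rac-cis-2-isopropylcyclohepta-3,5-dien-1-ol
Product: 6 rac-trans-2-isopropylcyclohepta-3,5-dien-1-yl acetate
Conditions: PPh3, DIAD, AcOH, toluene, 0 °C to rt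
Reagents that add atoms: acetic acid, CC(=O)O
Why: Mitsunobu esterification with SN2 inversion at the carbinol carbon, acetate entering on the face anti to isopropyl, should convert the cis alcohol into the trans acetate required at C7/C8.

Step 4
Reactants: 6 rac-trans-2-isopropylcyclohepta-3,5-dien-1-yl acetate
Product: 7 (1S,2S)-2-isopropylcyclohepta-3,5-dien-1-yl acetate
Conditions: Candida rugosa lipase, pH 7 phosphate buffer/MTBE, rt, stopped just past half conversion; chromatography
Reagents that add atoms: none
Why: lipase-catalysed enantioselective ester hydrolysis (kinetic resolution) should cleave the (1R,2R)-acetate, whose carbinol carbon has the configuration lipases prefer for secondary alcohols, and leave (1S,2S)-7, which fixes the absolute configuration of the route.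

Step 5
Reactants: 7 (1S,2S)-2-isopropylcyclohepta-3,5-dien-1-yl acetate
Product: 9 (1S,2S,3R)-3-hydroxy-6-oxo-2-isopropylcyclohept-4-en-1-yl acetate, via bicyclic endoperoxide 8 (not isolated)
Conditions: O2, meso-tetraphenylporphyrin (cat.), visible light, CH2Cl2, −30 °C; then Et3N (0.2 equiv), 0 °C
Reagents that add atoms: dioxygen, O=O
Why: [4+2] cycloaddition of singlet oxygen to the cyclic 1,3-diene anti to the allylic isopropyl group should set C6–O and C10–O α, and the Kornblum–DeLaMare rearrangement should remove the less hindered bridgehead hydrogen (H-10, flanked by CH2 and not by the isopropyl-bearing carbon) to give the C10 ketone and the C6 hydroxyl.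

Step 6
Reactants: 9 (1S,2S,3R)-3-hydroxy-6-oxo-2-isopropylcyclohept-4-en-1-yl acetate
Product: 10 (1S,2R,3R)-6-oxo-2-isopropylcyclohept-4-ene-1,3-diyl diacetate
Conditions: Ac2O, pyridine, CH2Cl2, 0 °C
Reagents that add atoms: acetic anhydride, CC(=O)OC(C)=O
Why: standard O-acylation of the secondary allylic alcohol under weakly basic conditions that should not trigger E1cB loss of the β-acetoxy group.

Step 7
Reactants: 10 (1S,2R,3R)-6-oxo-2-isopropylcyclohept-4-ene-1,3-diyl diacetate; 11 1,1-dimethoxyethene
Product: 12 (1S,2S,3R,4S,7S)-9,9-dimethoxy-6-oxo-3-isopropylbicyclo[5.2.0]nonane-2,4-diyl diacetate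
Conditions: 11 (10 equiv), hν (350 nm, Pyrex), CH2Cl2, −40 °C; crude product used directly
Reagents that add atoms: 1,1-dimethoxyethene (11), C=C(OC)OC
Why: enone–alkene [2+2] photocycloaddition through the twisted (trans-cycloheptenone-like) excited enone, which characteristically gives trans-fused bicyclo[5.2.0]nonan-2-ones with head-to-tail regiochemistry for electron-rich alkenes (acetal carbon on the β-carbon C5); the bond at C5 should form anti to the C6 acetate (H-5 α) and the bond at C1 on the opposite face (H-1 β).

Step 8
Reactants: 12 (1S,2S,3R,4S,7S)-9,9-dimethoxy-6-oxo-3-isopropylbicyclo[5.2.0]nonane-2,4-diyl diacetate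
Product: 13 (1S,2S,3R,4S,7S)-9,9-dimethoxy-6-methylidene-3-isopropylbicyclo[5.2.0]nonane-2,4-diyl diacetate
Conditions: Zn, CH2Br2, TiCl4 (reagent pre-formed in THF), CH2Cl2, 0 °C to rt
Reagents that add atoms: dibromomethane, BrCBr
Why: the non-basic Lombardo methylenation installs C10=C14 without enolisation, so the strained trans ring fusion at C1 is locked before it can epimerise, and acetates, the β-acetoxy ketone and the acetal should survive.

Step 9
Reactants: 13 (1S,2S,3R,4S,7S)-9,9-dimethoxy-6-methylidene-3-isopropylbicyclo[5.2.0]nonane-2,4-diyl diacetate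
Product: 14 (1S,2S,3R,4S,7S)-6-methylidene-9-oxo-3-isopropylbicyclo[5.2.0]nonane-2,4-diyl diacetate
Conditions: oxalic acid, wet SiO2, CH2Cl2, rt
Reagents that add atoms: water, O
Why: mild acid hydrolysis of the dimethyl acetal to the cyclobutanone, under conditions too weak to enolise the ketone towards C5 or to isomerise the 1,1-disubstituted alkene.

Step 10
Reactants: 14 (1S,2S,3R,4S,7S)-6-methylidene-9-oxo-3-isopropylbicyclo[5.2.0]nonane-2,4-diyl diacetate; 15 ethynylmagnesium bromide
Product: 16 (1S,2S,3R,4S,7S,9R)-9-ethynyl-9-hydroxy-6-methylidene-3-isopropylbicyclo[5.2.0]nonane-2,4-diyl diacetate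
Conditions: 15 (1.2 equiv), LaCl3·2LiCl (0.3 equiv), THF, −78 °C; then sat. aq. NH4Cl
Reagents that add atoms: ethynylmagnesium bromide (15), C#C[Mg]Br
Why: 1,2-addition of an alkynyl Grignard reagent to the highly electrophilic cyclobutanone, faster than attack on the acetates at low temperature; the slender acetylide should enter on the β face along the pseudo-axial trajectory (anti to the pseudo-axial α-C–H bonds at C5 and C2, as hydride does with 3-substituted cyclobutanones), placing the hydroxyl α.

Step 11
Reactants: 16 (1S,2S,3R,4S,7S,9R)-9-ethynyl-9-hydroxy-6-methylidene-3-isopropylbicyclo[5.2.0]nonane-2,4-diyl diacetate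
Product: 17 (1S,2S,3R,4S,7S,9R)-9-acetyl-9-hydroxy-6-methylidene-3-isopropylbicyclo[5.2.0]nonane-2,4-diyl diacetate
Conditions: Hg(OTf)2 (5 mol%), H2O (10 equiv), MeCN, 0 °C
Reagents that add atoms: water, O
Why: mercury-catalysed Markovnikov hydration of a terminal ethynyl carbinol to the α-hydroxy methyl ketone, run cold with excess water so that capture by water outruns any shift of the strained ring; no stereocentre is touched.

Step 12
Reactants: 17 (1S,2S,3R,4S,7S,9R)-9-acetyl-9-hydroxy-6-methylidene-3-isopropylbicyclo[5.2.0]nonane-2,4-diyl diacetate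
Product: 18 (3S,3aS,4S,5R,6S,8aS)-3-hydroxy-3-methyl-8-methylidene-2-oxo-5-isopropyldecahydroazulene-4,6-diyl diacetate
Conditions: Cu(OTf)2 (10 mol%), 2,6-di-tert-butylpyridine (20 mol%), CH2Cl2, 0 °C to rt
Reagents that add atoms: none
Why: Cu(OTf)2 binds the tertiary hydroxyl and the acetyl oxygen of 17 as a five-membered chelate (O–C3–C4=O syn-periplanar), and the C3–C5 bond, which stands perpendicular to the carbonyl plane, migrates from C3 to the acetyl carbon while C3–O becomes a carbonyl, an acyloin (α-ketol) rearrangement made irreversible by release of cyclobutane strain. The closest known reaction type is the Lewis-acid-mediated α-ketol ring expansion of 1-acylcyclobutanols to 2-hydroxy-2-alkylcyclopentanones, together with the chelate-controlled D-homoannulation of 17-hydroxy-20-keto steroids. No ring is closed by cyclisation: the cyclopentane (C1–C5) arises by a suprafacial 1,2-shift that inserts the former acetyl carbon (C4) between C3 and C5, enlarging the four-membered ring (C1, C2, C3, C5) by one atom. The new stereocentre C4 is set by the chelate geometry: with acetyl β and hydroxyl α on C3, C5 moves onto the carbonyl face it already overhangs, so the former carbonyl oxygen ends α (4α-OH) and the methyl β, while C5 migrates with retention and the trans ring fusion (1β-H, 5α-H) is carried over. The step needs migration of C5 in preference to C2, which the higher migratory aptitude of the more substituted ring-fusion carbon over the CH2 carbon should secure. Should step 10 have delivered the epimeric carbinol, the same 4α-hydroxy product would follow from the non-chelated (transoid, alkoxide) mode of the same rearrangement.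

Step 13
Reactants: 18 (3S,3aS,4S,5R,6S,8aS)-3-hydroxy-3-methyl-8-methylidene-2-oxo-5-isopropyldecahydroazulene-4,6-diyl diacetate
Product: 19 (2S,3S,3aS,4S,5R,6S,8aS)-2,3-dihydroxy-3-methyl-8-methylidene-5-isopropyldecahydroazulene-4,6-diyl diacetate
Conditions: Me4NBH(OAc)3, MeCN/AcOH, −20 °C
Reagents that add atoms: none
Why: hydroxyl-directed triacetoxyborohydride reduction in which the 4α-hydroxyl binds boron and delivers hydride to the α face of the C3 ketone, also the face anti to the β-methyl group, should give the 3β-alcohol (trans-diol) while acetates and the alkene are untouched.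

Step 14
Reactants: 19 (2S,3S,3aS,4S,5R,6S,8aS)-2,3-dihydroxy-3-methyl-8-methylidene-5-isopropyldecahydroazulene-4,6-diyl diacetate
Product: 20 CNP0147943.1, (2S,3S,3aS,4S,5R,6S,8aS)-3-hydroxy-3-methyl-8-methylidene-5-isopropyldecahydroazulene-2,4,6-triyl triacetate
Conditions: Ac2O, pyridine, DMAP (cat.), CH2Cl2, 0 °C to rt
Reagents that add atoms: acetic anhydride, CC(=O)OC(C)=O
Why: DMAP-catalysed acylation should be selective for the secondary C3 hydroxyl over the hindered tertiary C4 hydroxyl under these mild conditions, completing the triacetate.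

**Compound list**

1 | tropone (cyclohepta-2,4,6-trien-1-one) | O=C1C=CC=CC=C1 | starting material
2 | isopropylmagnesium bromide | CC(C)[Mg]Br | starting material
3 | bromomagnesium 7-isopropylcyclohepta-1,3,5-trien-1-olate (racemic, not isolated) | CC(C)C1C=CC=CC=C1O[Mg]Br | intermediate
4 | rac-2-isopropylcyclohepta-3,5-dien-1-one | CC(C)C1C=CC=CCC1=O | intermediate
5 | rac-cis-2-isopropylcyclohepta-3,5-dien-1-ol (racemic; (1R,2S) enantiomer drawn) | C1=CC=C[C@H](C(C)C)[C@H](O)C1 | intermediate
6 | rac-trans-2-isopropylcyclohepta-3,5-dien-1-yl acetate (racemic; (1S,2S) enantiomer drawn) | C1=CC=C[C@H](C(C)C)[C@@H](OC(C)=O)C1 | intermediate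
7 | (1S,2S)-2-isopropylcyclohepta-3,5-dien-1-yl acetate | C1=CC=C[C@H](C(C)C)[C@@H](OC(C)=O)C1 | intermediate
8 | (1R,2R,3S,5R)-2-isopropyl-6,7-dioxabicyclo[3.2.2]non-8-en-3-yl acetate (endoperoxide, O–O bridge α, not isolated) | [C@@H]1(OO2)C[C@H](OC(C)=O)[C@@H](C(C)C)[C@H]2C=C1 | intermediate
9 | (1S,2S,3R)-3-hydroxy-6-oxo-2-isopropylcyclohept-4-en-1-yl acetate (C10 ketone, 6α-OH, 8α-OAc, 7β-isopropyl) | O=C1C[C@H](OC(C)=O)[C@@H](C(C)C)[C@H](O)C=C1 | intermediate
10 | (1S,2R,3R)-6-oxo-2-isopropylcyclohept-4-ene-1,3-diyl diacetate | O=C1C[C@H](OC(C)=O)[C@@H](C(C)C)[C@H](OC(C)=O)C=C1 | intermediate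
11 | 1,1-dimethoxyethene | C=C(OC)OC | starting material
12 | (1S,2S,3R,4S,7S)-9,9-dimethoxy-6-oxo-3-isopropylbicyclo[5.2.0]nonane-2,4-diyl diacetate (trans-fused) | O=C1C[C@H](OC(C)=O)[C@@H](C(C)C)[C@H](OC(C)=O)[C@@H]2[C@@H]1CC2(OC)OC | intermediate
13 | (1S,2S,3R,4S,7S)-9,9-dimethoxy-6-methylidene-3-isopropylbicyclo[5.2.0]nonane-2,4-diyl diacetate | C=C1C[C@H](OC(C)=O)[C@@H](C(C)C)[C@H](OC(C)=O)[C@@H]2[C@@H]1CC2(OC)OC | intermediate
14 | (1S,2S,3R,4S,7S)-6-methylidene-9-oxo-3-isopropylbicyclo[5.2.0]nonane-2,4-diyl diacetate | C=C1C[C@H](OC(C)=O)[C@@H](C(C)C)[C@H](OC(C)=O)[C@@H]2[C@@H]1CC2=O | intermediate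
15 | ethynylmagnesium bromide | C#C[Mg]Br | starting material
16 | (1S,2S,3R,4S,7S,9R)-9-ethynyl-9-hydroxy-6-methylidene-3-isopropylbicyclo[5.2.0]nonane-2,4-diyl diacetate (hydroxyl α, ethynyl β) | C=C1C[C@H](OC(C)=O)[C@@H](C(C)C)[C@H](OC(C)=O)[C@@H]2[C@@H]1C[C@]2(O)C#C | intermediate
17 | (1S,2S,3R,4S,7S,9R)-9-acetyl-9-hydroxy-6-methylidene-3-isopropylbicyclo[5.2.0]nonane-2,4-diyl diacetate | C=C1C[C@H](OC(C)=O)[C@@H](C(C)C)[C@H](OC(C)=O)[C@@H]2[C@@H]1C[C@]2(O)C(C)=O | intermediate
18 | (3S,3aS,4S,5R,6S,8aS)-3-hydroxy-3-methyl-8-methylidene-2-oxo-5-isopropyldecahydroazulene-4,6-diyl diacetate (3-oxo, 4α-OH) | C=C1C[C@H](OC(C)=O)[C@@H](C(C)C)[C@H](OC(C)=O)[C@@H]2[C@@H]1CC(=O)[C@@]2(C)O | intermediate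
19 | (2S,3S,3aS,4S,5R,6S,8aS)-2,3-dihydroxy-3-methyl-8-methylidene-5-isopropyldecahydroazulene-4,6-diyl diacetate (3β-OH, 4α-OH) | C=C1C[C@H](OC(C)=O)[C@@H](C(C)C)[C@H](OC(C)=O)[C@@H]2[C@@H]1C[C@H](O)[C@@]2(C)O | intermediate
20 | CNP0147943.1, (2S,3S,3aS,4S,5R,6S,8aS)-3-hydroxy-3-methyl-8-methylidene-5-isopropyldecahydroazulene-2,4,6-triyl triacetate | C=C1C[C@H](OC(C)=O)[C@@H](C(C)C)[C@H](OC(C)=O)[C@@H]2[C@@H]1C[C@H](OC(C)=O)[C@@]2(C)O | target

**Totals**

Total step count: 14. Longest linear sequence: 14 steps (from tropone).

**Steps most likely to fail**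

Step 12 (key step). The risk is migration of the CH2 carbon C2 in place of C5, or partial passage through a non-chelated transition state that erodes the configuration at C4. The fallback sets out from 16. Cationic gold catalysis ((4-CF3C6H4)3PAuCl, AgSbF6, CH2Cl2, rt) expands the 1-ethynylcyclobutanol by stereospecific 1,2-shift of the more substituted ring carbon C5 onto the gold-bound alkyne, a reaction type with firm precedent for this regiochemistry. This should give 3-oxo-1βH,5αH-guaia-4(15),10(14)-diene-6α,8α-diyl diacetate F1. Mukaiyama-type hydration of the exocyclic enone (Mn(dpm)3 with dpm = dipivaloylmethanate, PhSiH3, O2, iPrOH, 0 °C; then P(OEt)3) adds hydrogen to C15, and the C4 radical should be captured by O2 anti to the C5–C6 bond, on the α face. This gives the 4α-hydroxy ketone and comes back to the route at 18.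

Step 7. The risk is poor facial discrimination when the first bond forms at C5 (the small C6 acetate competing with the C7 isopropyl group), or loss of the trans ring fusion by enolisation at C1. The fallback sets out from 9. Silylation (tBuPh2SiCl, imidazole, DMF) gives the C6 tert-butyldiphenylsilyl ether of hydroxy enone 9 F2, in which a bulky temporary steering group on C6–O should force the alkene to bond to C5 anti to it. Photocycloaddition with 11 under the conditions of step 7 should then give the 6-O-silyl analogue of photoadduct 12 F3. Lombardo methylenation gives the 6-O-silyl analogue of 13 F4. Desilylation (Bu4NF, AcOH, THF) gives the 6-hydroxy analogue of 13 F5. Acetylation (Ac2O, pyridine) comes back to the route at 13.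

Step 5. The risk is proton removal at the wrong bridgehead (C6–H) in the Kornblum–DeLaMare step, or E1cB loss of the C8 acetate once the β-acetoxy ketone meets the amine. The fallback sets out from 7. Photooxygenation as before gives endoperoxide 8, and the O–O bond is then cleaved reductively in the same flask with thiourea (MeOH, 0 °C). This gives (1S,2S,3R,6R)-3,6-dihydroxy-2-isopropylcyclohept-4-en-1-yl acetate F6, the cis-enediol. Chemoselective oxidation of the less hindered allylic carbinol at C10 with MnO2 (CH2Cl2, rt), with no base present, comes back to the route at 9.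

**Further compounds**

F1 | step 12 | 3-oxo-1βH,5αH-guaia-4(15),10(14)-diene-6α,8α-diyl diacetate | C=C1C[C@H](OC(C)=O)[C@@H](C(C)C)[C@H](OC(C)=O)[C@@H]2[C@@H]1CC(=O)C2=C
F2 | step 7 | C6 tert-butyldiphenylsilyl ether of hydroxy enone 9 | O=C1C[C@H](OC(C)=O)[C@@H](C(C)C)[C@H](O[Si](c2ccccc2)(c2ccccc2)C(C)(C)C)C=C1
F3 | step 7 | 6-O-tert-butyldiphenylsilyl analogue of photoadduct 12 (trans-fused) | O=C1C[C@H](OC(C)=O)[C@@H](C(C)C)[C@H](O[Si](c3ccccc3)(c3ccccc3)C(C)(C)C)[C@@H]2[C@@H]1CC2(OC)OC
F4 | step 7 | 6-O-tert-butyldiphenylsilyl analogue of 13 | C=C1C[C@H](OC(C)=O)[C@@H](C(C)C)[C@H](O[Si](c3ccccc3)(c3ccccc3)C(C)(C)C)[C@@H]2[C@@H]1CC2(OC)OC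
F5 | step 7 | 6-hydroxy analogue of 13 | C=C1C[C@H](OC(C)=O)[C@@H](C(C)C)[C@H](O)[C@@H]2[C@@H]1CC2(OC)OC
F6 | step 5 | (1S,2S,3R,6R)-3,6-dihydroxy-2-isopropylcyclohept-4-en-1-yl acetate | O[C@@H]1C[C@H](OC(C)=O)[C@@H](C(C)C)[C@H](O)C=C1
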